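The readings are simulated with made-up constants.

Slowness is what you read first here: after 48.0 h the winter run still holds 71 % of its electrophile.

| setting | winter | dawn | autumn | theta | eta |
|---|---|---|---|---|---|
| electrophile | 0.33 M | 0.33 M | 0.33 M | 0.33 M | 0.33 M |
| nucleophile | 0.36 M | 0.60 M | 0.61 M | 0.400 M | 0.790 M |
| remark | run made earlier | run made earlier | run made earlier |  |  |
| time |  |  |  | 3.0 d | 3.0 d |

| run | time / h | electrophile / % | target / % |
|---|---|---|---|
| winter | 4.00 | 96 | 7 |
| winter | 8.00 | 89 | 7 |
| winter | 15.0 | 86 | 16 |
| winter | 25.0 | 73 | 25 |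
| winter | 48.0 | 71 | 29 |
| dawn | 10.0 | 81 | 23 |
| dawn | 20.0 | 66 | 33 |
| dawn | 30.0 | 63 | 33 |
| dawn | 40.0 | 62 | 41 |
| dawn | 48.0 | 57 | 44 |
| autumn | 5.00 | 85 | 10 |
| autumn | 12.0 | 78 | 19 |
| autumn | 25.0 | 68 | 30 |
| autumn | 40.0 | 61 | 38 |
| autumn | 48.0 | 55 | 47 |

(each reading ± 2 percentage points)

- the analysis behind the earlier runs scatters by 2 percentage points, standard deviation
- what may be going on: 2 nucleophile -> self-condensation product; nucleophile + acid set free <-> protonated nucleophile; nucleophile <-> dormant form; electrophile + nucleophile -> acid set free + target; electrophile + acid set free -> side product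

- part of the electrophile that has reacted at the end, theta
- part of the electrophile that has reacted at the end, eta
- what raising the concentration of nucleophile from its lowest to its highest value here does to the part of the electrophile that has reacted (changes below 5 percentage points count as none) (no change / it rises / it falls)

1. Count turnovers. Take ln(charged [electrophile] / remaining [electrophile]), the count a pseudo-first-order reckoning uses, and divide it by the charged [nucleophile]. Call this S, the count per molar.

2. At 48.0 h, the winter run gives 0.951 M⁻¹, the dawn run 0.937 M⁻¹ and the autumn run 0.980 M⁻¹. The nucleophile charges differ, yet S barely moves. These are readings with a scatter of 2 percentage points; their mean is 0.956 M⁻¹.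

3. Now the time. The winter and autumn runs both have a reading at 25.0 h, where their mean S is 0.753 M⁻¹. So the stretch up to 48.0 h gained 0.212 M⁻¹. I let the next 24.0 h gain the same, which gives S at the asked time, 1.17 M⁻¹.

4. Theta looks like the winter run: 0.400 M of nucleophile against 0.36 M. The winter run reached 29.0 %. By my count, theta's charge read at 48.0 h gives 31.8 %, while the winter charge read at 3.0 d gives 34.3 %, so the extra day is worth more than the extra charge. Together they give 37.3 % for theta, and eta comes to 60.3 %.

5. The forecast says 36 % for theta and 58 % for eta, slightly below mine, and for the trend it says it rises: “Conversion clearly rises with nucleophile.”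

6. The flask gives 37.8 % for theta and 59.4 % for eta. The trend: it rises, by 22 points.

    2 nucleophile → self-condensation product (k = 6.25 × 10⁻⁶ M⁻¹ s⁻¹)
    nucleophile + acid set free ⇌ protonated nucleophile, settled at all times (K = 7070 M⁻¹)
    nucleophile ⇌ dormant form (K = 0.685, k = 1.55 × 10⁻⁵ s⁻¹)
    electrophile + nucleophile → acid set free + target (k = 1.62 × 10⁻⁵ M⁻¹ s⁻¹)
    electrophile + acid set free → side product (k = 1.78 × 10⁻⁵ M⁻¹ s⁻¹)

7. Backed out of these results, S is 1.19 M⁻¹ in theta and 1.14 M⁻¹ in eta, beside my 1.17 M⁻¹. The difference in [nucleophile] may be called the main reason for the gap: eta, given theta's charge, stands at 37.8 % instead of 59.4 %. Carry 1.17 M⁻¹ to the neighbour of eta charged with 2.0 M of nucleophile and read at the same 3.0 d: the count gives 90.4 %, and that flask gives 85.8 %.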